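**Plan**

- Feature: in the upper flavan unit, ring C (O1, C2, C3, C4, C4a, C8a) holds the O1–C8a–C4a–C4 array of an ortho-quinone methide, and its cis C2-aryl/C3-oxygen pair corresponds to a Z-1,2-disubstituted alkene.
- Cuts, in order: the eight O–benzyl bonds; C3–O of the upper unit (back to C3–Si); C3–C4 and O1–C2 of ring C together as a [4+2] retron; C4–C4a (aldehyde plus phenol); the C8–CHO bond of the catechin unit; the Si–C(sp) bond of the silane.
- Forward: (+)-catechin is perbenzylated, brominated and formylated at C8; a magnesium phenoxide adds through its ortho carbon to give the o-hydroxybenzhydrol; an alkynylsilane is semi-reduced to the Z-vinylsilane; the acid-generated quinone methide and the silane close ring C, the only ring made; Si→OH and hydrogenolysis finish.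
- Stereochemistry: the lower unit (2R,3S) comes from (+)-catechin; C2/C3 cis from the Z alkene; C3/C4 trans from exo approach of the silane; the absolute sense at C4 from a chiral phosphoric acid; C3–OH from stereoretentive Tamao–Fleming oxidation.

Key step: step 8

Assumption: the name gambiriin C is taken to mean exactly the SMILES given, i.e. epiafzelechin-(4β→8)-catechin with upper unit 2R,3R,4R and lower unit 2R,3S. Flavan numbering is used for both units. (−)-Epiafzelechin, which appears only in one fallback, is taken as a purchasable natural product.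

**Route**

Step 1
Reactants: 1 (+)-catechin
Product: 2 5,7,3',4'-tetra-O-benzyl-(+)-catechin
Conditions: BnBr (4.4 equiv), K2CO3, DMF, 0 °C → rt
Reagents that add atoms: benzyl bromide, BrCc1ccccc1
Why: Williamson ether synthesis: carbonate ionises only the four phenols, so the secondary 3-OH stays free and the C2 and C3 stereocentres of (+)-catechin are carried through unchanged.

Step 2
Reactants: 2 5,7,3',4'-tetra-O-benzyl-(+)-catechin
Product: 3 3,5,7,3',4'-penta-O-benzyl-(+)-catechin
Conditions: NaH, BnBr, DMF, 0 °C → rt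
Reagents that add atoms: benzyl bromide, BrCc1ccccc1
Why: Williamson O-alkylation of the sodium alkoxide caps the last hydroxyl, which would otherwise quench the organolithium of step 4 and the magnesium phenoxide of step 5; only the O–H bond reacts, so C3 keeps its configuration.

Step 3
Reactants: 3 3,5,7,3',4'-penta-O-benzyl-(+)-catechin
Product: 4 8-bromo-3,5,7,3',4'-penta-O-benzylcatechin
Conditions: NBS (1.0 equiv), CH2Cl2, −78 °C → rt
Reagents that add atoms: N-bromosuccinimide, O=C1CCC(=O)N1Br
Why: Electrophilic aromatic bromination: of the two free A-ring positions of per-O-alkylated flavan-3-ols, C8 is the one that reacts first with one equivalent of NBS at low temperature, and the B ring is less activated.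

Step 4
Reactants: 4 8-bromo-3,5,7,3',4'-penta-O-benzylcatechin
Product: 6 penta-O-benzylcatechin-8-carbaldehyde, via 8-lithio-penta-O-benzylcatechin 5 (not isolated)
Conditions: n-BuLi, THF, −78 °C; DMF, −78 → 0 °C; H2O
Reagents that add atoms: N,N-dimethylformamide, CN(C)C=O
Why: Bromine–lithium exchange followed by Bouveault formylation; at −78 °C exchange outruns benzylic deprotonation of the benzyl ethers, and the hemiaminal alkoxide releases the aldehyde only on aqueous work-up.

Step 5
Reactants: 7 3,5-bis(benzyloxy)phenol; 6 penta-O-benzylcatechin-8-carbaldehyde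
Product: 9 3,5-bis(benzyloxy)-2-[hydroxy(penta-O-benzylcatechin-8-yl)methyl]phenol (o-hydroxybenzhydrol; both carbinol epimers), via bromomagnesium 3,5-bis(benzyloxy)phenoxide 8 (not isolated)
Conditions: EtMgBr, Et2O, 0 °C; solvent switch to toluene; 6, rt; pH 7 buffer
Reagents that add atoms: none
Why: Ortho-specific hydroxyalkylation of a magnesium phenoxide: in a non-coordinating solvent magnesium binds both the phenoxide and the aldehyde oxygen and delivers the ortho carbon through a six-membered chelate, which rules out para attack; the new carbinol centre forms without control but is erased in step 8.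

Step 6
Reactants: 10 1-(benzyloxy)-4-ethynylbenzene; 11 benzylchlorodimethylsilane
Product: 13 benzyl{[4-(benzyloxy)phenyl]ethynyl}dimethylsilane, via lithium [4-(benzyloxy)phenyl]acetylide 12 (not isolated)
Conditions: n-BuLi, THF, −78 °C; 11, −78 °C → rt
Reagents that add atoms: none
Why: Deprotonation of the terminal alkyne and nucleophilic substitution at silicon by the lithium acetylide, a standard C-silylation that leaves the aryl benzyl ether alone.

Step 7
Reactants: 13 benzyl{[4-(benzyloxy)phenyl]ethynyl}dimethylsilane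
Product: 14 (Z)-benzyl{2-[4-(benzyloxy)phenyl]ethenyl}dimethylsilane
Conditions: H2 (1 atm), Lindlar catalyst, quinoline, EtOAc, rt, stopped after 1 equiv H2
Reagents that add atoms: none
Why: Lindlar semi-hydrogenation delivers both hydrogens to the same face of the adsorbed alkyne and so gives the Z alkene; the poisoned palladium should hydrogenolyse neither the aryl benzyl ether nor the Si–benzyl group.

Step 8
Reactants: 9 o-hydroxybenzhydrol; 14 (Z)-benzyl{2-[4-(benzyloxy)phenyl]ethenyl}dimethylsilane
Product: 16 benzyl[(2R,3R,4R)-5,7-bis(benzyloxy)-2-[4-(benzyloxy)phenyl]-4-(penta-O-benzylcatechin-8-yl)chroman-3-yl]dimethylsilane (2,3-cis; 3,4-trans), via (E)-o-quinone methide 15 (not isolated)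
Conditions: (R)-TRIP (10 mol %), 5 Å MS, toluene, −20 °C; 9 added slowly to 14 (5 equiv)
Reagents that add atoms: none
Why: Proposed new method: the phosphoric acid dehydrates 9 to the E-configured o-quinone methide 15 and stays bound to its oxygen, the silicon-bearing carbon of 14 attacks the methide carbon C4 because the charge that develops at C2 is stabilised both by the 4-benzyloxyphenyl group and by the β-silicon effect, and the quinone oxygen then closes onto C2 within one concerted but asynchronous inverse-demand [4+2] event. The closest known reactions are Brønsted-acid-catalysed [4+2] cycloadditions of o-quinone methides generated in situ from o-hydroxybenzyl alcohols with styrenes (same regiochemistry) and the ipso attack of carbocations on vinylsilanes; a vinylsilane as the 2π partner of an o-quinone methide has no precedent. Ring C is closed as a six-membered ring by cycloaddition, and if the event were stepwise the O1–C2 bond would form by 6-endo capture of the β-silyl benzylic cation by the phenoxide oxygen. C2/C3 cis follows from suprafacial addition to the Z alkene, C3/C4 trans from an exo approach that keeps the silyl and aryl groups of 14 away from the 5-benzyloxy-flanked heterodiene, and the absolute configuration at C4 (and with it C2 and C3) from the chiral phosphate, which is expected to shield one face of the planar methide because the remote catechin stereocentres give little bias of their own. The step needs regio-, diastereo- and face selectivity as well as chemoselectivity over self-alkylation by the electron-rich rings: silicon plus the para-oxygenated aryl group secure the first, the Z geometry and the bulk of SiMe2Bn the second, the catalyst the third, and slow addition of 9 to an excess of 14 over molecular sieves the last.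

Step 9
Reactants: 16 3-silyl flavan
Product: 18 5,7,4'-tri-O-benzylepiafzelechin-(4β→8)-3,5,7,3',4'-penta-O-benzylcatechin, via 3-(hydroxydimethylsilyl) flavan 17 (not isolated)
Conditions: TBAF, THF, 0 °C → rt; then KHCO3, 30% H2O2, MeOH, 40 °C
Reagents that add atoms: hydrogen peroxide, OO
Why: Tamao–Fleming oxidation of a benzyldimethylsilyl group: fluoride cleaves the Si–benzyl bond to silanol 17, hydroperoxide adds to silicon and C3 migrates from silicon to oxygen with retention, so the silicon-bearing configuration becomes the 3-hydroxyl configuration; no free phenol is present to be oxidised, and the axial C3–Si bond lies gauche to C2–O1, which works against anti β-elimination.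

Step 10
Reactants: 18 octabenzyl dimer
Product: 19 epiafzelechin-(4β→8)-catechin (target)
Conditions: H2 (1 atm), Pd(OH)2/C, THF–MeOH–H2O, rt
Reagents that add atoms: none
Why: Catalytic hydrogenolysis of the seven aryl benzyl ethers and the one alkyl benzyl ether is the standard unmasking of benzylated oligomeric flavan-3-ols; no stereocentre is involved and the interflavan C4–C8 bond should survive the neutral conditions.

**Compound list**

1 | (+)-catechin, (2R,3S) | O[C@H]1Cc2c(O)cc(O)cc2O[C@@H]1c1ccc(O)c(O)c1 | starting material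
2 | 5,7,3',4'-tetra-O-benzyl-(+)-catechin, (2R,3S)-5,7-bis(benzyloxy)-2-[3,4-bis(benzyloxy)phenyl]chroman-3-ol | O[C@H]1Cc2c(OCc3ccccc3)cc(OCc3ccccc3)cc2O[C@@H]1c1ccc(OCc2ccccc2)c(OCc2ccccc2)c1 | intermediate
3 | 3,5,7,3',4'-penta-O-benzyl-(+)-catechin, (2R,3S) | C(c1ccccc1)O[C@H]1Cc2c(OCc3ccccc3)cc(OCc3ccccc3)cc2O[C@@H]1c1ccc(OCc2ccccc2)c(OCc2ccccc2)c1 | intermediate
4 | 8-bromo-3,5,7,3',4'-penta-O-benzylcatechin, (2R,3S) | C(c1ccccc1)O[C@H]1Cc2c(OCc3ccccc3)cc(OCc3ccccc3)c(Br)c2O[C@@H]1c1ccc(OCc2ccccc2)c(OCc2ccccc2)c1 | intermediate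
5 | 8-lithio-penta-O-benzylcatechin, (2R,3S) | C(c1ccccc1)O[C@H]1Cc2c(OCc3ccccc3)cc(OCc3ccccc3)c([Li])c2O[C@@H]1c1ccc(OCc2ccccc2)c(OCc2ccccc2)c1 | intermediate (not isolated)
6 | penta-O-benzylcatechin-8-carbaldehyde, (2R,3S) | C(c1ccccc1)O[C@H]1Cc2c(OCc3ccccc3)cc(OCc3ccccc3)c(C=O)c2O[C@@H]1c1ccc(OCc2ccccc2)c(OCc2ccccc2)c1 | intermediate
7 | 3,5-bis(benzyloxy)phenol | Oc1cc(OCc2ccccc2)cc(OCc2ccccc2)c1 | starting material
8 | bromomagnesium 3,5-bis(benzyloxy)phenoxide | Br[Mg]Oc1cc(OCc2ccccc2)cc(OCc2ccccc2)c1 | intermediate (not isolated)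
9 | 3,5-bis(benzyloxy)-2-[hydroxy(penta-O-benzylcatechin-8-yl)methyl]phenol, lower unit (2R,3S), carbinol carbon as both epimers | Oc1cc(OCc2ccccc2)cc(OCc2ccccc2)c1C(O)c1c(OCc2ccccc2)cc(OCc2ccccc2)c2c1O[C@H](c1ccc(OCc3ccccc3)c(OCc3ccccc3)c1)[C@@H](OCc1ccccc1)C2 | intermediate
10 | 1-(benzyloxy)-4-ethynylbenzene | C#Cc1ccc(OCc2ccccc2)cc1 | starting material
11 | benzylchlorodimethylsilane | C[Si](C)(Cl)Cc1ccccc1 | starting material
12 | lithium [4-(benzyloxy)phenyl]acetylide | [Li]C#Cc1ccc(OCc2ccccc2)cc1 | intermediate (not isolated)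
13 | benzyl{[4-(benzyloxy)phenyl]ethynyl}dimethylsilane | C[Si](C)(Cc1ccccc1)C#Cc1ccc(OCc2ccccc2)cc1 | intermediate
14 | (Z)-benzyl{2-[4-(benzyloxy)phenyl]ethenyl}dimethylsilane | C[Si](C)(Cc1ccccc1)/C=C\c1ccc(OCc2ccccc2)cc1 | intermediate
15 | (E)-3,5-bis(benzyloxy)-6-[(penta-O-benzylcatechin-8-yl)methylidene]cyclohexa-2,4-dien-1-one (o-quinone methide; aryl anti to C=O; lower unit 2R,3S) | O=C1C=C(OCc2ccccc2)C=C(OCc2ccccc2)/C1=C\c1c(OCc2ccccc2)cc(OCc2ccccc2)c2c1O[C@H](c1ccc(OCc3ccccc3)c(OCc3ccccc3)c1)[C@@H](OCc1ccccc1)C2 | intermediate (not isolated)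
16 | benzyl[(2R,3R,4R)-5,7-bis(benzyloxy)-2-[4-(benzyloxy)phenyl]-4-[(2R,3S)-3,5,7-tris(benzyloxy)-2-[3,4-bis(benzyloxy)phenyl]chroman-8-yl]chroman-3-yl]dimethylsilane (2,3-cis; 3,4-trans) | O(Cc5ccccc5)c1ccc(cc1)[C@H]1Oc2cc(OCc5ccccc5)cc(OCc5ccccc5)c2[C@H](c2c(OCc5ccccc5)cc(OCc5ccccc5)c3c2O[C@H](c4ccc(OCc5ccccc5)c(OCc5ccccc5)c4)[C@@H](OCc5ccccc5)C3)[C@H]1[Si](C)(C)Cc5ccccc5 | intermediate
17 | [(2R,3R,4R)-5,7-bis(benzyloxy)-2-[4-(benzyloxy)phenyl]-4-(penta-O-benzylcatechin-8-yl)chroman-3-yl]dimethylsilanol | O(Cc5ccccc5)c1ccc(cc1)[C@H]1Oc2cc(OCc5ccccc5)cc(OCc5ccccc5)c2[C@H](c2c(OCc5ccccc5)cc(OCc5ccccc5)c3c2O[C@H](c4ccc(OCc5ccccc5)c(OCc5ccccc5)c4)[C@@H](OCc5ccccc5)C3)[C@H]1[Si](C)(C)O | intermediate (not isolated)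
18 | (2R,3R,4R)-5,7-bis(benzyloxy)-2-[4-(benzyloxy)phenyl]-4-[(2R,3S)-3,5,7-tris(benzyloxy)-2-[3,4-bis(benzyloxy)phenyl]chroman-8-yl]chroman-3-ol (5,7,4'-tri-O-benzylepiafzelechin-(4β→8)-penta-O-benzylcatechin) | O(Cc5ccccc5)c1ccc(cc1)[C@H]1Oc2cc(OCc5ccccc5)cc(OCc5ccccc5)c2[C@H](c2c(OCc5ccccc5)cc(OCc5ccccc5)c3c2O[C@H](c4ccc(OCc5ccccc5)c(OCc5ccccc5)c4)[C@@H](OCc5ccccc5)C3)[C@H]1O | intermediate
19 | epiafzelechin-(4β→8)-catechin, (2R,3S)-2-(3,4-dihydroxyphenyl)-8-[(2R,3R,4R)-3,5,7-trihydroxy-2-(4-hydroxyphenyl)chroman-4-yl]chroman-3,5,7-triol (gambiriin C as given) | Oc1ccc([C@H]2Oc3cc(O)cc(O)c3[C@H](c3c(O)cc(O)c4c3O[C@H](c3ccc(O)c(O)c3)[C@@H](O)C4)[C@H]2O)cc1 | target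

**Count and risks**

Total steps: 10. Longest linear sequence: 8 steps (1, 2, 3, 4, 5, 8, 9, 10 from (+)-catechin); steps 6 and 7 form the two-step silane branch.

Steps most likely to fail:

1. Step 8 (new method). The stabilised quinone methide may be alkylated by the electron-rich rings of a second molecule faster than by the weakly nucleophilic, hindered vinylsilane. The β-silyl cation may lose silicon (alkenylation) instead of closing the ring. The catalyst may impose little or the wrong facial bias.
 Fallback, known chemistry, sets out from 3 and returns at 18: the interflavan bond is made by Lewis-acid-promoted Friedel–Crafts-type coupling of a C4-oxygenated flavan-3-ol with a C8 nucleophile. Purchased (−)-epiafzelechin (Oc1ccc(cc1)[C@H]1Oc2cc(O)cc(O)c2C[C@H]1O) is benzylated on its three phenols (BnBr, K2CO3, DMF) to 5,7,4'-tri-O-benzylepiafzelechin F1. DDQ with 2-ethoxyethanol in CH2Cl2 should oxidise the benzylic C4–H and give the 3,4-trans 4-(2-ethoxyethoxy) ether F2. TMSOTf in CH2Cl2 at −78 °C then ionises F2 in the presence of an excess of 3, whose C8 should attack the C4 cation from the face opposite the C3 oxygen and the B ring, giving 18 directly; step 10 follows.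

2. Step 9. Fluoride attack at silicon may trigger β-elimination across C3–C2 with opening of ring C, or the hindered silicon may resist formation of the peroxysilicate.
 Fallback, sets out from 10 and returns at 18: the hydroxyl surrogate is changed so that silicon already carries an oxygen ligand and no Si–C cleavage by naked fluoride is needed. Acetylide 12, made from 10 as in step 6, is quenched with excess diethoxydimethylsilane to give {[4-(benzyloxy)phenyl]ethynyl}(ethoxy)dimethylsilane F3. Lindlar semi-hydrogenation gives (Z)-{2-[4-(benzyloxy)phenyl]ethenyl}(ethoxy)dimethylsilane F4. Cycloaddition with 9 under the conditions of step 8 (via 15) should give the 3-[ethoxy(dimethyl)silyl] flavan F5. This is oxidised under the buffered alkoxysilane protocol (H2O2, KF, KHCO3, THF–MeOH), which tolerates β-oxygen substituents, to 18.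

3. Step 5. The magnesium phenoxide may fail to add to the doubly ortho-substituted, electron-rich aldehyde, or the product may ionise in the flask and capture a second phenol (triarylmethane formation).
 Fallback, sets out from 7 (and uses 4) and returns at 9: the polarity is reversed. Magnesium-mediated ortho-formylation of 7 (MgCl2, Et3N, paraformaldehyde, MeCN, reflux) gives 2,4-bis(benzyloxy)-6-hydroxybenzaldehyde F6. Silylation (TBSCl, imidazole, DMF) gives its tert-butyldimethylsilyl ether F7. Aryllithium 5, generated from 4 with n-BuLi at −78 °C, adds to F7 to give the O-silylated benzhydrol F8; a silyl shift to the carbinol oxygen would be harmless. TBAF in THF at 0 °C liberates 9.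

Further compounds
F1 | step 8 | (2R,3R)-5,7-bis(benzyloxy)-2-[4-(benzyloxy)phenyl]chroman-3-ol (5,7,4'-tri-O-benzylepiafzelechin) | O(Cc5ccccc5)c1ccc(cc1)[C@H]1Oc2cc(OCc5ccccc5)cc(OCc5ccccc5)c2C[C@H]1O
F2 | step 8 | (2R,3R,4S)-5,7-bis(benzyloxy)-2-[4-(benzyloxy)phenyl]-4-(2-ethoxyethoxy)chroman-3-ol (3,4-trans) | O(Cc5ccccc5)c1ccc(cc1)[C@H]1Oc2cc(OCc5ccccc5)cc(OCc5ccccc5)c2[C@H](OCCOCC)[C@H]1O
F3 | step 9 | {[4-(benzyloxy)phenyl]ethynyl}(ethoxy)dimethylsilane | CCO[Si](C)(C)C#Cc1ccc(OCc2ccccc2)cc1
F4 | step 9 | (Z)-{2-[4-(benzyloxy)phenyl]ethenyl}(ethoxy)dimethylsilane | CCO[Si](C)(C)/C=C\c1ccc(OCc2ccccc2)cc1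
F5 | step 9 | [(2R,3R,4R)-5,7-bis(benzyloxy)-2-[4-(benzyloxy)phenyl]-4-(penta-O-benzylcatechin-8-yl)chroman-3-yl](ethoxy)dimethylsilane | O(Cc5ccccc5)c1ccc(cc1)[C@H]1Oc2cc(OCc5ccccc5)cc(OCc5ccccc5)c2[C@H](c2c(OCc5ccccc5)cc(OCc5ccccc5)c3c2O[C@H](c4ccc(OCc5ccccc5)c(OCc5ccccc5)c4)[C@@H](OCc5ccccc5)C3)[C@H]1[Si](C)(C)OCC
F6 | step 5 | 2,4-bis(benzyloxy)-6-hydroxybenzaldehyde | O=Cc1c(O)cc(OCc2ccccc2)cc1OCc1ccccc1
F7 | step 5 | 2,4-bis(benzyloxy)-6-[(tert-butyldimethylsilyl)oxy]benzaldehyde | O=Cc1c(O[Si](C)(C)C(C)(C)C)cc(OCc2ccccc2)cc1OCc1ccccc1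
F8 | step 5 | {2,4-bis(benzyloxy)-6-[(tert-butyldimethylsilyl)oxy]phenyl}(penta-O-benzylcatechin-8-yl)methanol, lower unit (2R,3S), both carbinol epimers | CC(C)(C)[Si](C)(C)Oc1cc(OCc2ccccc2)cc(OCc2ccccc2)c1C(O)c1c(OCc2ccccc2)cc(OCc2ccccc2)c2c1O[C@H](c1ccc(OCc3ccccc3)c(OCc3ccccc3)c1)[C@@H](OCc1ccccc1)C2
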